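**Plan**

- Numbering (daucane): C1 quaternary ring-fusion carbon bearing methyl C15, C2 CHOH, C3 CH2, C4 C(OH)i-Pr, C5 ring-fusion CH, C6 CH–O-acyl, C7 CH2, C8 =C(CH3), C9 =CH, C10 CH2; β is the face of C15.
- Retrosynthesis: (a) the O6–acyl bond and the C2 carbinol (from a C2 ketone) go last; (b) C15 is traced back to an ester that makes C1 a soft enolate carbon; (c) C8=C9 and C10–C1 are cut together, releasing a C9–C10 vinylphosphonium unit and a cyclopentanone; (d) C4–i-Pr, C5–C6 (aldol) and C1–C15 (conjugate addition) lead back to (R)-4-silyloxycyclopentenone.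
- Enabling feature: on the arc C1–C5–C6–C7–C8 of the seven-membered ring, C1 is a quaternary carbon next to the C2 oxygen (a latent ketone enolate carbon) and C8 is a methyl-bearing sp2 carbon (a latent methyl ketone), while C9 and C10 between them carry only hydrogen. A two-carbon Michael acceptor/ylide reagent can therefore close the five-carbon arc in a (5+2) Michael/Wittig annulation.
- Forward order: the five-membered ring comes from the chiral pool (three-component conjugate addition/aldol, then i-PrMgCl); the seven-membered ring is closed by the annulation, with an O4/O6 acetonide as a temporary third ring; then C15 ester → CH3, acylation of O6 and reduction of C2.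
- Stereochemistry: the C2 silyl ether of 4 (later erased) relays through C1 to C5 (trans,trans addition); C6 comes from the anti aldol of the ring E-enolate; C4 from addition anti to the C5 side chain; C1 from alkylation of a planar enolate on the convex α face (stereoconvergent); C2 from hydride delivery by the 4β-OH.

Key step: step 9

Remark: aldehyde 3 is treated as not purchasable and is made in steps 1 and 2; C1 of β-keto ester 11 is configurationally labile (its SMILES shows one epimer), and C2 of diol 15 is an inconsequential epimer mixture left undefined.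

**Step 1**
Reactants: 1 methyl (R)-3-hydroxybutanoate
Product: 2 methyl (R)-3-(tert-butyldimethylsilyloxy)butanoate
Conditions: TBSCl, imidazole, DMF, rt
Reagents that add atoms: tert-butyldimethylsilyl chloride, CC(C)(C)[Si](C)(C)Cl
Why: Routine silylation of a secondary alcohol; this centre (future C8) is a placeholder that is later oxidised to the methyl ketone.

**Step 2**
Reactants: 2 methyl (R)-3-(tert-butyldimethylsilyloxy)butanoate
Product: 3 (R)-3-(tert-butyldimethylsilyloxy)butanal
Conditions: i-Bu2AlH (1.05 equiv), CH2Cl2, −78 °C; aqueous work-up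
Reagents that add atoms: none
Why: Partial reduction of an ester, which should stop at the aldehyde because the tetrahedral aluminium hemiacetal is stable at −78 °C.

**Step 3**
Reactants: 4 (R)-4-(tert-butyldimethylsilyloxy)cyclopent-2-en-1-one; 3 (R)-3-(tert-butyldimethylsilyloxy)butanal
Product: 6 three-component adduct (cyclopentan-4-one: 1α-vinyl; 2β-OTBS; 5β-hydroxyalkyl; 6S; 8R), via bromomagnesium enolate 5 (not isolated)
Conditions: CH2=CHMgBr (1.3 equiv), CuBr·SMe2 (10 mol %), THF, −78 °C; then 3, −78 °C; H2O quench at −78 °C
Reagents that add atoms: vinylmagnesium bromide, C=C[Mg]Br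
Why: Noyori-type three-component coupling (copper-catalysed conjugate addition, then aldol) in which vinyl should add to C1 anti to the C2 silyl ether, the regiodefined enolate should be attacked at C5 anti to the vinyl group, and the closed Zimmerman–Traxler transition state of the ring E-enolate should give the anti C5/C6 aldol (6S), the 8R silyloxy centre of 3 being 1,3-anti to the new carbinol.

**Step 4**
Reactants: 6 three-component adduct
Product: 7 4β,6-diol (C4 = C(β-OH)(α-i-Pr))
Conditions: i-PrMgCl (3 equiv), CeCl3 (3 equiv), THF, −78 → −20 °C; H2O quench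
Reagents that add atoms: isopropylmagnesium chloride, CC(C)[Mg]Cl
Why: Organocerium 1,2-addition to an enolisable ketone, expected on the α face anti to the adjacent C5 side chain (and to the 2β-silyl ether), which sets the 4β-OH/4α-isopropyl centre.

**Step 5**
Reactants: 7 4β,6-diol
Product: 8 O4/O6 acetonide
Conditions: 2-methoxypropene, PPTS (cat.), CH2Cl2, 0 °C → rt
Reagents that add atoms: 2-methoxypropene, COC(C)=C
Why: Acetonide formation of the 1,3-diol should give a cis-fused 1,3-dioxane that protects both hydroxyls and holds C7 equatorial; no new stereocentre is formed.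

**Step 6**
Reactants: 8 O4/O6 acetonide
Product: 9 1α-methyl ester (C15)
Conditions: O3, NaOH (2.5 M in MeOH), CH2Cl2, −78 °C
Reagents that add atoms: ozone, [O-][O+]=O; methanol, CO
Why: Marshall ozonolysis in alkaline methanol should convert the only alkene, the terminal vinyl group, directly into the methyl ester that will activate C1.

**Step 7**
Reactants: 9 1α-methyl ester
Product: 10 2,8-diol
Conditions: TBAF, AcOH, THF, rt
Reagents that add atoms: none
Why: Buffered fluoride cleavage should remove both secondary TBS ethers and leave the acetonide and the ester intact.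

**Step 8**
Reactants: 10 2,8-diol
Product: 11 β-keto ester methyl ketone
Conditions: Dess–Martin periodinane, pyridine, CH2Cl2, rt
Reagents that add atoms: none
Why: Double Dess–Martin oxidation should give the C2 ketone (β-keto ester) and the C8 methyl ketone at once, erasing the relay centres C2 and C8.

**Step 9**
Reactants: 11 β-keto ester methyl ketone; 12 vinyltriphenylphosphonium bromide
Product: 14 methyl 4β,6α-isopropylidenedioxy-2-oxodauc-8-en-15-oate, via phosphorus ylide 13 (not isolated)
Conditions: NaH (1.05 equiv), DMF, 0 °C; 12 (1.2 equiv), rt; then dilution to 0.01 M, 60 °C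
Reagents that add atoms: none
Why: Proposed new method: deprotonation of 11 at C1 gives a soft β-keto ester enolate that adds to the vinylphosphonium salt 12 (Michael addition, C10–C1 bond), and the β-ylide 13 so formed then attacks the C8 methyl ketone and collapses through an oxaphosphetane (intramolecular Wittig reaction, C8=C9 bond, loss of Ph3P=O), while enolate aldol addition to C8 is reversible and drains into the annulation. The closest known reaction is the Schweizer annulation of keto-substituted stabilised enolates with vinyltriphenylphosphonium bromide, established for five- and six-membered rings and in Michael–Michael–Wittig cascades; its (5+2) mode on an enolate carbon and a ketone in a 1,5 relationship is the untested element. The cycloheptene closes by attack of the ylide carbon C9 on the exocyclic C8 carbonyl (seven-membered ring containing the new, necessarily cis, C=C), whereas attack on the C2 ketone or the ester would require a cyclobutene and is not expected. The new quaternary stereocentre C1 is set in the Michael step, where the electrophile should approach the planar enolate on the convex α face of the cis-fused cyclopentanone/1,3-dioxane bicycle, anti to the C5–C6 bond, so that both C1 epimers and the enol of 11 converge on one product with C10 α and the ester (future C15) β, which is the trans ring fusion. The step needs C- over O-alkylation (secured by the soft acceptor), deprotonation at C1 only (β-keto ester versus methyl ketone acidity, one equivalent of base) and a ketone within reach (the dioxane chair holds C7 equatorial and gauche to C1 about the C5–C6 bond, as in the product). Dilution and heat in the Wittig stage are meant to suppress intermolecular olefination.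

**Step 10**
Reactants: 14 methyl 4β,6α-isopropylidenedioxy-2-oxodauc-8-en-15-oate
Product: 15 4β,6α-isopropylidenedioxydauc-8-ene-2,15-diol
Conditions: LiAlH4, THF, 0 °C → rt
Reagents that add atoms: none
Why: Hydride reduction of ester and ketone, where the configuration of the new C2 carbinol is irrelevant because it is reoxidised in step 11.

**Step 11**
Reactants: 15 4β,6α-isopropylidenedioxydauc-8-ene-2,15-diol
Product: 16 4β,6α-isopropylidenedioxy-2-oxodauc-8-en-15-al
Conditions: Dess–Martin periodinane, pyridine, CH2Cl2, rt
Reagents that add atoms: none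
Why: Dess–Martin oxidation of both alcohols should restore the C2 ketone and give a non-enolisable neopentyl aldehyde at C15.

**Step 12**
Reactants: 16 4β,6α-isopropylidenedioxy-2-oxodauc-8-en-15-al
Product: 18 4β,6α-isopropylidenedioxydauc-8-en-2-one, via tosylhydrazone 17 (not isolated)
Conditions: TsNHNH2 (1.05 equiv), THF, rt; then catecholborane, CHCl3, 0 °C; then NaOAc·3H2O, 60 °C
Reagents that add atoms: none
Why: The aldehyde should condense selectively (the ketone is flanked by quaternary C1), and Kabalka reduction of the tosylhydrazone (hydride addition, sulfinate loss, N2 extrusion from the diazene) should turn CHO into the C15 methyl group.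

**Step 13**
Reactants: 18 4β,6α-isopropylidenedioxydauc-8-en-2-one
Product: 19 4β,6α-dihydroxydauc-8-en-2-one
Conditions: PPTS, MeOH, 40 °C
Reagents that add atoms: none
Why: Mild acid transacetalisation should remove the acetonide without dehydrating the tertiary β-hydroxy ketone.

**Step 14**
Reactants: 19 4β,6α-dihydroxydauc-8-en-2-one
Product: 20 6α-(4-acetoxybenzoyloxy)-4β-hydroxydauc-8-en-2-one
Conditions: 4-acetoxybenzoyl chloride, pyridine, DMAP (cat.), CH2Cl2, 0 °C → rt
Reagents that add atoms: 4-acetoxybenzoyl chloride, CC(=O)Oc1ccc(cc1)C(Cl)=O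
Why: DMAP-catalysed acylation should occur only at the secondary 6α-hydroxyl, the tertiary 4β-hydroxyl being inert and C2 still being a ketone.

**Step 15**
Reactants: 20 6α-(4-acetoxybenzoyloxy)-4β-hydroxydauc-8-en-2-one
Product: 21 6α-(4-acetoxybenzoyloxy)dauc-8-ene-2α,4β-diol
Conditions: Me4NBH(OAc)3, MeCN–AcOH (1:1), −30 → 0 °C
Reagents that add atoms: none
Why: Evans–Saksena hydroxyl-directed reduction, in which boron should bind the 4β-oxygen and deliver hydride to the β face of the C2 ketone, giving the 2α-alcohol (anti-1,3-diol) against the bias of the angular methyl group.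

**Step 16**
Reactants: 21 6α-(4-acetoxybenzoyloxy)dauc-8-ene-2α,4β-diol
Product: 22 target
Conditions: K2CO3 (0.2 equiv), MeOH, 0 °C
Reagents that add atoms: none
Why: Methanolysis of the aryl acetate should be much faster than that of the hindered secondary benzoate, which is further deactivated once the phenoxide forms.

**Compound list**

1 | methyl (R)-3-hydroxybutanoate | C[C@@H](O)CC(=O)OC | starting material
2 | methyl (R)-3-(tert-butyldimethylsilyloxy)butanoate | C[C@@H](O[Si](C)(C)C(C)(C)C)CC(=O)OC | intermediate
3 | (R)-3-(tert-butyldimethylsilyloxy)butanal | C[C@@H](O[Si](C)(C)C(C)(C)C)CC=O | intermediate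
4 | (R)-4-(tert-butyldimethylsilyloxy)cyclopent-2-en-1-one | O=C1C=C[C@H](O[Si](C)(C)C(C)(C)C)C1 | starting material
5 | bromomagnesium enolate (C4=C5) of trans-4-(TBSO)-3-vinylcyclopentanone (1α-vinyl, 2β-OTBS) | C=C[C@H]1[C@H](O[Si](C)(C)C(C)(C)C)CC(O[Mg]Br)=C1 | intermediate
6 | 2,3-trans-3,4-trans-2-[(1S,3R)-1-hydroxy-3-(TBSO)butyl]-4-(TBSO)-3-vinylcyclopentan-1-one (daucane: C4 ketone, 1α-vinyl, 2β-OTBS, 5β side chain, anti aldol, 6S, 8R) | C=C[C@H]1[C@H](O[Si](C)(C)C(C)(C)C)CC(=O)[C@@H]1[C@@H](O)C[C@@H](C)O[Si](C)(C)C(C)(C)C | intermediate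
7 | diol: as 6 with C4 = C(β-OH)(α-isopropyl) | C=C[C@H]1[C@H](O[Si](C)(C)C(C)(C)C)C[C@@](O)(C(C)C)[C@@H]1[C@@H](O)C[C@@H](C)O[Si](C)(C)C(C)(C)C | intermediate
8 | O4/O6 acetonide of 7 (cis-fused 1,3-dioxane, C7 equatorial) | C=C[C@H]1[C@H](O[Si](C)(C)C(C)(C)C)C[C@]2(C(C)C)OC(C)(C)O[C@@H](C[C@@H](C)O[Si](C)(C)C(C)(C)C)[C@H]12 | intermediate
9 | methyl ester: as 8 with 1α-CO2CH3 (C15) in place of vinyl | COC(=O)[C@H]1[C@H](O[Si](C)(C)C(C)(C)C)C[C@]2(C(C)C)OC(C)(C)O[C@@H](C[C@@H](C)O[Si](C)(C)C(C)(C)C)[C@H]12 | intermediate
10 | diol: as 9 with free 2β-OH and (8R)-OH | COC(=O)[C@H]1[C@H](O)C[C@]2(C(C)C)OC(C)(C)O[C@@H](C[C@@H](C)O)[C@H]12 | intermediate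
11 | β-keto ester: as 10 with C2 ketone and C8 methyl ketone (C1 labile) | COC(=O)[C@H]1C(=O)C[C@]2(C(C)C)OC(C)(C)O[C@@H](CC(C)=O)[C@H]12 | intermediate
12 | vinyltriphenylphosphonium bromide | C=C[P+](c1ccccc1)(c1ccccc1)c1ccccc1.[Br-] | starting material
13 | phosphorus ylide: 11 alkylated at C1 (α face) by CH2–CH=PPh3, ester β | COC(=O)[C@]1(CC=P(c2ccccc2)(c2ccccc2)c2ccccc2)C(=O)C[C@]2(C(C)C)OC(C)(C)O[C@@H](CC(C)=O)[C@H]12 | intermediate
14 | methyl 4β,6α-isopropylidenedioxy-2-oxodauc-8-en-15-oate (trans-fused, 5α-H) | COC(=O)[C@]12CC=C(C)C[C@@H]3OC(C)(C)O[C@@](C(C)C)(CC1=O)[C@@H]23 | intermediate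
15 | 4β,6α-isopropylidenedioxydauc-8-ene-2,15-diol (C2 epimers) | OC[C@]12CC=C(C)C[C@@H]3OC(C)(C)O[C@@](C(C)C)(CC1O)[C@@H]23 | intermediate
16 | 4β,6α-isopropylidenedioxy-2-oxodauc-8-en-15-al | O=C[C@]12CC=C(C)C[C@@H]3OC(C)(C)O[C@@](C(C)C)(CC1=O)[C@@H]23 | intermediate
17 | 15-(4-methylbenzenesulfonyl)hydrazone of 16 | Cc1ccc(cc1)S(=O)(=O)N/N=C/[C@]12CC=C(C)C[C@@H]3OC(C)(C)O[C@@](C(C)C)(CC1=O)[C@@H]23 | intermediate
18 | 4β,6α-isopropylidenedioxydauc-8-en-2-one | C[C@]12CC=C(C)C[C@@H]3OC(C)(C)O[C@@](C(C)C)(CC1=O)[C@@H]23 | intermediate
19 | 4β,6α-dihydroxydauc-8-en-2-one | CC1=CC[C@]2(C)[C@@H]([C@@H](O)C1)[C@](O)(C(C)C)CC2=O | intermediate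
20 | 6α-(4-acetoxybenzoyloxy)-4β-hydroxydauc-8-en-2-one | CC1=CC[C@]2(C)[C@@H]([C@@H](OC(=O)c3ccc(OC(C)=O)cc3)C1)[C@](O)(C(C)C)CC2=O | intermediate
21 | 6α-(4-acetoxybenzoyloxy)dauc-8-ene-2α,4β-diol | CC1=CC[C@]2(C)[C@@H]([C@@H](OC(=O)c3ccc(OC(C)=O)cc3)C1)[C@](O)(C(C)C)C[C@@H]2O | intermediate
22 | 6α-(4-hydroxybenzoyloxy)dauc-8-ene-2α,4β-diol (1R,2S,4R,5S,6S in daucane numbering) | CC1=CC[C@]2(C)[C@@H]([C@@H](OC(=O)c3ccc(O)cc3)C1)[C@](O)(C(C)C)C[C@@H]2O | target

**Summary**

Total step count: 16. Longest linear sequence: 16 steps (1 → 2 → 3 → 6 → … → 22); 14 steps from enone 4.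

Steps most likely to fail:

Step 9 (proposed new method). The Michael addition is expected to proceed, but the seven-membered Wittig closure may lose out to intermolecular olefination or to quenching of the ylide by proton transfer. The fallback uses known chemistry, sets out from 11 and returns to 14. C-Allylation of 11 (allyl bromide, K2CO3, acetone; same convex-face approach) should give the allyl keto ester F1. Chemoselective Wittig methylenation of the unhindered methyl ketone (Ph3P=CH2, THF, 0 °C) should give the diene F2. Ring-closing metathesis (second-generation Grubbs catalyst, CH2Cl2, 40 °C) should then form C8=C9 and deliver 14.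

Step 3. The aldol may show poor simple diastereoselection at C6, or the enolate may equilibrate and lose the β-silyloxy group before it is trapped. The fallback sets out from 4 and returns to 6. The conjugate addition is run in the presence of Me3SiCl to isolate the silyl enol ether F3. A Mukaiyama aldol of F3 with 3 (BF3·OEt2, CH2Cl2, −78 °C) then proceeds through an open transition state, in which the aldehyde face is set by 1,3-anti induction from the β-silyloxy centre of 3 and the enol ether face by the vinyl group.

Step 12. Hydrazone formation at the neopentyl aldehyde may be incomplete, the C2 ketone may be reduced or condensed as well, or the formyl group may be lost by retro-Claisen cleavage. The fallback sets out from 15 and returns to 18. Primary-selective iodination (I2, PPh3, imidazole, toluene, 80 °C) should give the primary iodide F4. Radical reduction (Bu3SnH, AIBN, toluene, 80 °C) should give the 15-methyl alcohol F5. Dess–Martin oxidation of the C2 carbinol then gives 18.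

**Further compounds**

F1 | step 9 | C1-allyl keto ester (allyl α, ester β; acetonide and methyl ketone as in 11) | COC(=O)[C@]1(CC=C)C(=O)C[C@]2(C(C)C)OC(C)(C)O[C@@H](CC(C)=O)[C@H]12
F2 | step 9 | diene: F1 with the C8 ketone converted into C8(CH3)=CH2 | COC(=O)[C@]1(CC=C)C(=O)C[C@]2(C(C)C)OC(C)(C)O[C@@H](CC(C)=C)[C@H]12
F3 | step 3 | trimethylsilyl enol ether (C4=C5) of trans-4-(TBSO)-3-vinylcyclopentanone | C=C[C@H]1[C@H](O[Si](C)(C)C(C)(C)C)CC(O[Si](C)(C)C)=C1
F4 | step 12 | 15-iodo-4β,6α-isopropylidenedioxydauc-8-en-2-ol | IC[C@]12CC=C(C)C[C@@H]3OC(C)(C)O[C@@](C(C)C)(CC1O)[C@@H]23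
F5 | step 12 | 4β,6α-isopropylidenedioxydauc-8-en-2-ol | C[C@]12CC=C(C)C[C@@H]3OC(C)(C)O[C@@](C(C)C)(CC1O)[C@@H]23
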